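**Slow tail.** The slowness in these flasks lies after L, not in it: in Saturday's run L falls with a time constant of about 0.303 h as read, yet Z then stands flat out to 8.00 h.

| setting | Saturday's | Sunday's | Tuesday's | cedar | birch | maple | larch |
|---|---|---|---|---|---|---|---|
| L | 0.18 M | 0.18 M | 0.088 M | 0.050 M | 0.060 M | 0.060 M | 0.18 M |
| D | 0.11 M | 0.19 M | 0.18 M | 0.120 M | 0.120 M | 0.250 M | 0.180 M |
| remark | run made earlier | run made earlier | run made earlier |  |  |  |  |
| time |  |  |  | 15 h | 15 h | 15 h | 15 h |

| run | time / h | Z / % | L / % |
|---|---|---|---|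
| Saturday's | 0.667 | 3.1 | 11.1 |
| Saturday's | 1.00 | 4.7 | 4.5 |
| Saturday's | 2.00 | 9.4 | 0.2 |
| Saturday's | 4.00 | 7.4 | 0 |
| Saturday's | 8.00 | 9.6 | 1.1 |
| Sunday's | 1.50 | 9.2 | 2.1 |
| Sunday's | 3.00 | 7.6 | 0 |
| Sunday's | 5.00 | 9.2 | 0.9 |
| Sunday's | 6.00 | 10.9 | 0 |
| Sunday's | 8.00 | 9.1 | 0 |
| Tuesday's | 1.50 | 15.8 | 0.2 |
| Tuesday's | 3.00 | 17.6 | 0 |
| Tuesday's | 5.00 | 17.5 | 0 |
| Tuesday's | 6.00 | 16.9 | 0 |
| Tuesday's | 8.00 | 17.9 | 0.9 |

(scatter of a reading: 1 percentage point)



- all flasks from highest to lowest amount of Z, in percent of the L charged, at 15 h (cedar / birch / maple / larch)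
- the amount of Z, in percent of the L charged of the flask you put first, at 15 h
- the amount of Z, in percent of the L charged of the flask you put last, at 15 h

**The ceiling.** The last readings, turned into amounts of Z, are 0.0173 M on Saturday, 0.0164 M on Sunday and 0.0158 M on Tuesday. Their mean, 0.0165 M, is the ceiling, the height of the flat stretch. Divided by a flask's L charge, it becomes that flask's ceiling share.

**Upper bound.** Read as an upper estimate, not a proven limit, the ceiling shares are 32.9% for cedar and 27.5% for birch and maple; the share for larch is 9.15%, with the scatter of the readings on either side of it.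

**Lower bound.** Larch has Sunday's L and nearly its D, so my bracket for larch is Sunday's flat readings, 7.6% to 10.9%. The others are harder. A height indifferent to D looks to me like a quasi-steady state, with Z made and lost in step with D, fed by some form of L that the readings do not show and whose amount they do not give. If that feed ends while D remains, Z can fall, so their lower bound drops to nil. As fractions of the L charge, D stands at 2.00 in birch, below Tuesday's 2.05, and at 2.40 in cedar and 4.17 in maple. My reckoning therefore puts birch first and maple last.

**The forecast.** It reads “a fixed absolute cap” and gives cedar > maple > birch > larch, with 31% and 9%. Both numbers lie inside the brackets, but its order differs from mine.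

**The result.** The flasks give birch > cedar > larch > maple: birch 23.4%, cedar 16.4%, larch 10.0%, maple 0.219%.

    D + Z → Q (k = 9.85 /M/h)
    D → G (k = 0.163 /h)
    X + G → Z (k = 34.0 /M/h)
    L → X (k = 3.18 /h)

**Maple's fall.** Maple ends at 0.219%, far under its ceiling share, with X at 0% and Q at 99.8%. The reason is the turning of D + Z into Q: with that step taken away, maple holds 100% of Z. The neighbouring flask, maple's charge with D cut to 0.062 M, has 1.03 equiv of D to L. It still holds 34.6% of X at the end, and its Z stands at 29.0% against the ceiling share of 27.5%.

The runs come from a simulation with made-up constants, noise included.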